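## Structural features

The target is a germacranolide of the melampolide type: a cyclodeca-1(10),4-diene (C1–C10) in which C1=C10 is Z and C4=C5 is E, both trisubstituted and together a 1,5-diene, fused across C6–C7 to an α-methylene-γ-butyrolactone (C11, C12, C13, O6). Four stereocentres stand in a row: C6 (lactone oxygen), C7 (ring fusion), C8 (free hydroxyl) and C9 (acyloxy). H6 and H7 are cis, so the lactone is cis-fused, and the C8 and C9 oxygens are syn (threo) when C7–C10 is drawn extended. The acyl group on O9 is (2S,3S)-2,3-dimethyloxirane-2-carboxylate (epoxyangelate), whose two stereocentres are remote from the ring and best made separately. Fragile groups are the methylene lactone (conjugate acceptor towards hydride, amines and enolates), the trisubstituted epoxide (acid), the vicinal hydroxy ester (acyl migration from O9 to O8 under base) and the medium-ring 1,5-diene with allylic C–O bonds at C6 and C9 (acid-induced transannular cyclisation, Cope rearrangement on strong heating). The real difficulty is threefold: closing a ten-membered ring that already holds a Z and an E trisubstituted alkene, relaying configuration along C6–C9 on a conformationally mobile ring, and telling O8 from O9. The key step exploits the position of O6 on C6 next to C7: a two-carbon acetal tether on O6 (the future C12 and C11) reaches C7 in a 5-exo radical closure if C7=C8 is the alkene of an enone whose carbonyl is C9, and that carbonyl is afterwards the handle for both the C8 and the C9 oxygen.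

## Logic of the disconnections

33 to 32: the O8–Si bond is introduced backwards. O8 must be distinguishable from O9 when the acyl group goes on and inert when C11 is deprotonated. The gain is that every later operation sees at most one free hydroxyl. The demand is a final unmasking without base or strong acid.

32 to 28: the C11=C13 bond is cut. The methylene lactone would not survive hydride, enolate or nucleophilic-catalyst steps, so it comes late from the saturated lactone. The demand is one enolisation at C11 in the presence of the C9 ester, acceptable because that ester has no α-hydrogen.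

28 to 22 and 26: the acyl–O9 bond is cut. This is convergent and moves two stereocentres into a separate catalytic branch. The demand is acylation of a hindered allylic alcohol by an α-quaternary acid with O8 blocked.

26 to 25 to 24 to 23: the carboxyl is taken back to CH2OH so that the oxirane C–O bonds can be formed under ligand control on an allylic alcohol, and the alcohol is taken back to the purchasable Z ester. The demand is retention of the Z geometry and an oxidation that does not open the epoxide.

22 to 21 to 20 to 18: the C9–H bond, the O8–Si bond and the C8–O bond are cut in turn, returning both oxygenated centres to one C9 carbonyl. Two stereocentres are removed and C8 becomes the α′ position of an enone. The demand is facial control in the enolate oxidation (C7 as controller) and in the hydride addition (C8 as controller).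

18 to 17 to 16: C12 is taken back from the carboxyl to the acetal oxidation level, because an acetal-tethered radical cyclises readily whereas an ester-tethered one is held in the wrong conformation. The demand is hydrolysis and oxidation mild enough for the diene.

16 to 15 (key): the C7–C11 bond is cut.
- The lactone ring and the C7 stereocentre disappear and a monocyclic trienone with a single stereocentre (C6) remains.
- The demands are 5-exo closure at C7 rather than at C5, and H6/H7 cis.
- Cis fusion is not guaranteed by the tether length on a ten-membered ring; it has to come from the rotamer about C6–C7 that the ring enforces (see step 10).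
- The tether is placed on O6 before the ring exists, so that a free hydroxyl γ to the Z enone, which would close to a hemiketal and dehydrate to a furan, is never present.

15 to 14: the C7=C8 bond is cut (retro-metathesis). Both termini become monosubstituted alkenes, and the trisubstituted alkenes are spectators. The ring is exchanged for an open chain. The demand is a high-dilution closure of a strained ring onto an electron-poor alkene.

14 to 13 and 9: the C8–C9 bond is cut as an acyl substitution, so the sensitive vinyl ketone appears only one step before ring closure. The demand is that the amide stops at the ketone stage and that the bromoacetal tolerates the Grignard reagent.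

13 to 11 and 12: the O6–C12 acetal bond is cut. The tether doubles as the protecting group for O6. The demand is only chemoselective bromination of the vinyl ether.

11 to 8 and 9 (through 10): the C6–C7 bond is cut. The one stereocentre not set by relay becomes a catalytic enantioselective aldehyde addition. The demand is Re-face delivery of vinyl to an enal.

8 to 7 to 6: oxidation-level change at C6 and acyl interchange at C9. One operation converts the ester into the amide and frees O6.

6 to 4 and 5: the C1=C10 bond is cut as an olefination. The Z geometry is demanded of the phosphonate.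

4 to 2 to 1: the aldehyde carbon C1 is traced to the terminal alkene of 1 by C=C cleavage through the epoxide. C1–C6 with the E C4=C5 alkene is bought, not made. The demand is site-selective epoxidation.

## Other disconnections considered

Alternative 1: The cut is C5–C6, with the lactone C12–O6 bond opened as well.
- Forward step: the open-chain aldehyde A1 (E-alkenyl iodide at C5, aldehyde at C6, CH2CO2Me on C7, p-methoxybenzyl ether on O8, tert-butyldimethylsilyl ether on O9) would be treated with excess CrCl2 and catalytic NiCl2 at high dilution. The alkenylchromium species adds to the aldehyde (Nozaki–Hiyama–Kishi reaction) and the alkoxide closes onto the ester to give the cis-lactone A2.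
- In favour: this is among the most dependable closures for medium carbocycles. It tolerates esters and ethers, the E geometry of C4=C5 is fixed in the iodide, and C7–C9 are built in an open chain by reagent-controlled methods.
- Against: C6 is created in the ring-closing step under substrate control from an α-branched, epimerisable aldehyde, and only the adduct with O6 cis to C11 is useful. A1 holds three contiguous stereocentres and two orthogonal protecting groups that must be assembled linearly. After A2 the methylenation, two deprotections and the acylation remain. A large excess of divalent chromium is consumed.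
- Comparison: for the ring closure itself and for C8/C9 this plan is the better one, because neither depends on the conformation of a ten-membered ring. In functional-group tolerance of the key step the two are equal. The chosen plan is better at C6 (catalyst control before any ring exists) and in step economy, since 1 already supplies C1–C6 with the E alkene.

Alternative 2: The cut is the transannular C4–C9 bond.
- Forward step: the trans-decalin A3 (angular hydroxyl on C9, angular methyl on C4, equatorial mesylate on C5, C1=C10 inside a cyclohexene, cis-lactone and silyl ether already on ring B) would be treated with KOC(CH3)3. The C9 alkoxide pushes, C4–C9 breaks anti-periplanar to the C5–O bond (Grob fragmentation), and the ten-membered ketone A4 appears with the E C4=C5 alkene. A4 is the same compound as 21.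
- In favour: the fragmentation is stereospecific, so the E geometry follows from the chair. The Z alkene is necessarily Z in a six-membered ring. There is no entropic penalty of a medium-ring closure. C6, C7 and C8 are set on a rigid decalin.
- Against: A3 needs six stereocentres, two of them quaternary, three of which (C4, C5, C9) are built only to be destroyed, and an enantioselective route to it is long. The strongly basic step must spare a lactone, gives an α-silyloxy ketone that can epimerise at C8, and the angular alkoxide can take the silyl group from O8 before it fragments.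
- Comparison: from 21 onward the two plans are identical, so the end game is equal. The alternative is the better one for the geometry of C4=C5, for ring formation and for C8. The chosen plan is better in step and stereocentre economy and avoids strong base on the lactone, at the price of relying on ring conformation for C7, C8 and C9.

Alternative 3: The cut is C11–C12 together with C12–O6; the lactone carbonyl is removed as CO.
- Forward step: A5 (the ten-membered ring with free C6 hydroxyl, an ethynyl group on C7 cis to it, the silyl ether on O8 and the epoxy ester on O9) would be carbonylated with catalytic PdCl2/thiourea under CO. An alkoxycarbonyl complex of divalent palladium forms on O6, adds syn across the alkyne and is protonated, giving the methylene lactone A6. A6 is the same compound as 32.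
- In favour: carbonyl and exocyclic methylene arrive in one late, nearly neutral catalytic step. Neither an acetal oxidation nor a strong-base methylenation next to the epoxy ester is needed.
- Against: A5 already contains the ring, all four ring stereocentres and the cis C6/C7 relationship, so ring closure and C7 are only moved to an earlier, undefined stage, where an alkynyl group would have to be delivered to C7 with the same facial question. Divalent palladium is electrophilic towards the 1,5-diene, any zerovalent palladium formed can ionise the allylic C–O bonds at C6 and C9, and thiourea is a nucleophile towards the epoxide.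
- Comparison: as a last C–C bond formation the alternative is the better and shorter solution for the methylene lactone (one step against steps 11, 12 and 20). The final deprotection is equal. In overall structure-building the chosen plan is better, because its key step creates C7 and the lactone ring from a precursor with one stereocentre, whereas this one presupposes them.

Key step: step 10

Remark: ring compounds are discussed with germacrane numbering; in the cyclodeca[b]furan names 3a = C7, 4 = C8, 5 = C9 and 11a = C6, and CIP descriptors change along the route where substituent priorities change although the spatial arrangement does not.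
Remark: the acetal carbon of 13–16 forms without control; each is a pair of epimers at that carbon, the SMILES show one of them, and the centre disappears in step 12.
Remark: the sense of induction in step 6 is assumed to follow that of amino-alcohol-catalysed dialkylzinc additions; should it be opposite, the enantiomeric ligand is used.

## Route

Step 1
Reactants: 1 geranyl acetate, (2E)-3,7-dimethylocta-2,6-dien-1-yl acetate (commercial acetate of geraniol)
Product: 2 (2E)-5-(3,3-dimethyloxiran-2-yl)-3-methylpent-2-en-1-yl acetate (racemic at the epoxide carbon)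
Conditions: mCPBA (1.05 equiv), NaHCO3, CH2Cl2, 0 °C
Reagents that add atoms: 3-chloroperoxybenzoic acid, OOC(=O)c1cccc(Cl)c1
Why: Prilezhaev epoxidation; the remote trisubstituted alkene is the more electron-rich one because the allylic acetate deactivates the other, so one equivalent of peracid should epoxidise it selectively; the new centre is racemic and is destroyed in step 2.

Step 2
Reactants: 2 (2E)-5-(3,3-dimethyloxiran-2-yl)-3-methylpent-2-en-1-yl acetate
Product: 4 (2E)-3-methyl-6-oxohex-2-en-1-yl acetate, via diol 3 (not isolated)
Conditions: H5IO6, THF/H2O, 0 °C → rt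
Reagents that add atoms: none
Why: Acid-mediated opening of the epoxide by water at the tertiary carbon gives 3, and periodate glycol cleavage (Malaprade reaction) should release the aldehyde and acetone; the allylic acetate and the E alkene are not touched.

Step 3
Reactants: 4 (2E)-3-methyl-6-oxohex-2-en-1-yl acetate; 5 ethyl 2-[bis(2,2,2-trifluoroethoxy)phosphoryl]propanoate
Product: 6 ethyl (2Z,6E)-8-acetoxy-2,6-dimethylocta-2,6-dienoate
Conditions: 5, KN(SiMe3)2, 18-crown-6, THF, −78 °C; then 4, −78 °C
Reagents that add atoms: none
Why: Still–Gennari olefination; the electron-poor phosphonate with a dissociated potassium counter-ion eliminates from the kinetic adduct faster than it equilibrates, which should give the Z trisubstituted enoate (C1=C10 of the target); the acetate survives the non-nucleophilic conditions at −78 °C.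

Step 4
Reactants: 6 ethyl (2Z,6E)-8-acetoxy-2,6-dimethylocta-2,6-dienoate
Product: 7 (2Z,6E)-8-hydroxy-N-methoxy-N,2,6-trimethylocta-2,6-dienamide
Conditions: MeNH(OMe)·HCl (4 equiv), iPrMgCl (8 equiv), THF, −20 → 0 °C
Reagents that add atoms: N,O-dimethylhydroxylamine hydrochloride, CNOC.Cl
Why: Aminolysis of esters by the chloromagnesium amide of N,O-dimethylhydroxylamine (Weinreb amide formation); the conjugated ethyl ester becomes the amide and the acetate is cleaved in the same operation, so no separate deprotection is needed; the α-methyl-β-alkyl enoate is a poor Michael acceptor, so the Z geometry should be retained.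

Step 5
Reactants: 7 (2Z,6E)-8-hydroxy-N-methoxy-N,2,6-trimethylocta-2,6-dienamide
Product: 8 (2Z,6E)-N-methoxy-N,2,6-trimethyl-8-oxoocta-2,6-dienamide
Conditions: MnO2 (excess), CH2Cl2, rt
Reagents that add atoms: none
Why: MnO2 oxidises allylic alcohols selectively; the E enal (the C6 aldehyde) should form without touching the amide.

Step 6
Reactants: 8 (2Z,6E)-N-methoxy-N,2,6-trimethyl-8-oxoocta-2,6-dienamide; 9 vinylmagnesium bromide
Product: 11 (2Z,6E,8R)-8-hydroxy-N-methoxy-N,2,6-trimethyldeca-2,6,9-trienamide, via divinylzinc 10 (not isolated)
Conditions: (CH2=CH)2Zn [from 9 and ZnCl2, Et2O; dioxane, filtration], (1R,2S)-2-(dibutylamino)-1-phenylpropan-1-ol (10 mol %), PhMe, 0 °C; aq. NH4Cl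
Reagents that add atoms: none
Why: Amino-alcohol-catalysed addition of an alkenylzinc reagent to an aldehyde; 10 does not attack the amide, and the (1R,2S)-ligand, whose enantiomer directs organozinc reagents to the Si face, should deliver vinyl to the Re face of the enal and give the (R)-carbinol, which is C6 of the target.

Step 7
Reactants: 11 (2Z,6E,8R)-8-hydroxy-N-methoxy-N,2,6-trimethyldeca-2,6,9-trienamide; 12 ethyl vinyl ether
Product: 13 (2Z,6E,8R)-8-(2-bromo-1-ethoxyethoxy)-N-methoxy-N,2,6-trimethyldeca-2,6,9-trienamide (both acetal epimers)
Conditions: 12 (5 equiv), NBS (1.2 equiv), CH2Cl2, −40 → 0 °C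
Reagents that add atoms: N-bromosuccinimide, O=C1CCC(=O)N1Br
Why: Haloacetalisation, the first stage of the Ueno–Stork sequence; NBS brominates the electron-rich vinyl ether far faster than the other alkenes and the alcohol captures the oxocarbenium ion; the tether now also protects O6 through steps 8 and 9.

Step 8
Reactants: 13 (2Z,6E,8R)-8-(2-bromo-1-ethoxyethoxy)-N-methoxy-N,2,6-trimethyldeca-2,6,9-trienamide; 9 vinylmagnesium bromide
Product: 14 (4Z,8E,10R)-10-(2-bromo-1-ethoxyethoxy)-4,8-dimethyldodeca-1,4,8,11-tetraen-3-one
Conditions: CH2=CHMgBr (2.5 equiv), THF, −20 → 0 °C; inverse quench into cold 0.5 M HCl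
Reagents that add atoms: none
Why: Weinreb ketone synthesis, which stops at the ketone oxidation level; the primary bromide and the acetal are inert to the Grignard reagent at low temperature, and the cold acidic inverse quench protonates the released N,O-dimethylhydroxylamine before it can add to the vinyl ketone, which is used at once.

Step 9
Reactants: 14 (4Z,8E,10R)-10-(2-bromo-1-ethoxyethoxy)-4,8-dimethyldodeca-1,4,8,11-tetraen-3-one
Product: 15 (2Z,4R,5E,9Z)-4-(2-bromo-1-ethoxyethoxy)-6,10-dimethylcyclodeca-2,5,9-trien-1-one (germacrane locants: ketone C9, bromoacetal on O6)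
Conditions: second-generation Grubbs catalyst (H2IMes)(PCy3)Cl2Ru=CHPh (10 mol %, in portions), CH2Cl2 (0.001 M), 40 °C
Reagents that add atoms: none
Why: Ring-closing metathesis; ruthenium should load on the C7 vinyl group and close onto the vinyl ketone with loss of ethene, and from that carbene the E C4=C5 alkene excludes any smaller ring; high dilution suppresses cross-metathesis, and the Z enone is expected because a second E alkene next to C6 cannot be held in ten atoms (its geometry is in any case erased in step 10).

Step 10
Reactants: 15 (2Z,4R,5E,9Z)-4-(2-bromo-1-ethoxyethoxy)-6,10-dimethylcyclodeca-2,5,9-trien-1-one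
Product: 16 (3aR,6Z,10E,11aR)-2-ethoxy-6,10-dimethyl-3,3a,4,8,9,11a-hexahydrocyclodeca[b]furan-5(2H)-one (cis-fused, both acetal epimers)
Conditions: Bu3SnH (1.5 equiv), 2,2′-azobis(4-methoxy-2,4-dimethylvaleronitrile) (0.2 equiv), PhMe (0.02 M), 30 °C
Reagents that add atoms: none
Why: Tributylstannyl radicals abstract bromine from 15, the primary C11 radical adds to C7, and the resulting C8 radical, stabilised by the C9 carbonyl, abstracts hydrogen from Bu3SnH and carries the chain. The closest known reaction type is the Ueno–Stork haloacetal cyclisation onto cyclic enones and butenolides. The five-membered acetal ring (C11, C12, O, C6, C7) closes in the 5-exo-trig mode. The new stereocentre C7 is controlled by C6 through the rotamer about C6–C7: a two-atom tether alone would allow either fusion on a ten-membered ring, but the short C3–C2–C1=C10–C9 bridge should hold C5 syn-clinal to C8, and from that arrangement the only rotamer that puts O6 over a π-lobe of C7 leads, by attack from the outer face, to H6 and H7 cis. Attack at C7 rather than at the equally 5-exo C5 rests on polarity matching of the nucleophilic alkyl radical with the enone β-carbon, which the low temperature accentuates. A non-dilute stannane concentration is chosen because closure onto an enone is fast, so the C8 radical is reduced before it can add across the ring to C4=C5. Both acetal epimers react and converge in step 12.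

Step 11
Reactants: 16 (3aR,6Z,10E,11aR)-2-ethoxy-6,10-dimethyl-3,3a,4,8,9,11a-hexahydrocyclodeca[b]furan-5(2H)-one
Product: 17 (3aR,6Z,10E,11aR)-2-hydroxy-6,10-dimethyl-3,3a,4,8,9,11a-hexahydrocyclodeca[b]furan-5(2H)-one (lactol, both anomers)
Conditions: AcOH/THF/H2O (3:1:1), 40 °C
Reagents that add atoms: water, O
Why: Acid-catalysed hydrolysis of the cyclic acetal; mild aqueous acetic acid is chosen because the ring 1,5-diene is prone to acid-induced transannular cyclisation, which conjugation of C1=C10 with the C9 ketone retards at this stage.

Step 12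
Reactants: 17 (3aR,6Z,10E,11aR)-2-hydroxy-6,10-dimethyl-3,3a,4,8,9,11a-hexahydrocyclodeca[b]furan-5(2H)-one
Product: 18 (3aS,6Z,10E,11aR)-6,10-dimethyl-3a,4,8,9-tetrahydrocyclodeca[b]furan-2,5(3H,11aH)-dione (cis-fused keto lactone)
Conditions: Pr4N[RuO4] (5 mol %), N-methylmorpholine N-oxide, 4 Å MS, CH2Cl2, rt
Reagents that add atoms: none
Why: Ley–Griffith oxidation of a lactol to a lactone is fast and neutral; no other hydroxyl is present and the acetal epimers converge to one compound.

Step 13
Reactants: 18 (3aS,6Z,10E,11aR)-6,10-dimethyl-3a,4,8,9-tetrahydrocyclodeca[b]furan-2,5(3H,11aH)-dione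
Product: 20 (3aR,4R,6Z,10E,11aS)-4-hydroxy-6,10-dimethyl-3a,4,8,9-tetrahydrocyclodeca[b]furan-2,5(3H,11aH)-dione, via sodium enolate 19 (not isolated)
Conditions: NaN(SiMe3)2 (1.1 equiv), THF, −78 °C; 2-(phenylsulfonyl)-3-phenyloxaziridine, −78 °C; aq. NH4Cl
Reagents that add atoms: 2-(phenylsulfonyl)-3-phenyloxaziridine, O=S(=O)(c1ccccc1)N1OC1c1ccccc1
Why: Kinetic α′-deprotonation of the enone gives the cross-conjugated enolate 19 (the ketone is several pKa units more acidic than the lactone and C10 bears no hydrogen), and oxygen transfer from the N-sulfonyloxaziridine (Davis oxidation) gives the α-hydroxy ketone; with H7 eclipsing the enolate (allylic 1,3-strain) the oxidant should approach C8 from the peripheral face anti to the ring bond C7–C6, which corresponds to the required (8R) configuration.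

Step 14
Reactants: 20 (3aR,4R,6Z,10E,11aS)-4-hydroxy-6,10-dimethyl-3a,4,8,9-tetrahydrocyclodeca[b]furan-2,5(3H,11aH)-dione
Product: 21 (3aS,4R,6Z,10E,11aS)-6,10-dimethyl-4-(triethylsilyloxy)-3a,4,8,9-tetrahydrocyclodeca[b]furan-2,5(3H,11aH)-dione
Conditions: Et3SiCl, imidazole, DMF, 0 °C
Reagents that add atoms: chlorotriethylsilane, CC[Si](Cl)(CC)CC
Why: Silylation of a secondary alcohol; the triethylsilyl ether differentiates O8 from O9, supplies the polar α-substituent for Felkin–Anh control in step 15 and can be removed at the end without base.

Step 15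
Reactants: 21 (3aS,4R,6Z,10E,11aS)-6,10-dimethyl-4-(triethylsilyloxy)-3a,4,8,9-tetrahydrocyclodeca[b]furan-2,5(3H,11aH)-dione
Product: 22 (3aS,4R,5R,6Z,10E,11aS)-5-hydroxy-6,10-dimethyl-4-(triethylsilyloxy)-3a,4,5,8,9,11a-hexahydrocyclodeca[b]furan-2(3H)-one
Conditions: NaBH4, CeCl3·7H2O, MeOH, −78 → −40 °C
Reagents that add atoms: none
Why: Luche reduction; NaBH4/CeCl3 reduces the enone carbonyl 1,2 and leaves the lactone; hydride should add anti to the C8–O bond in the Felkin–Anh arrangement (the silyl ether does not chelate), giving the 8,9-syn (threo) relationship, which is (9R).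

Step 16
Reactants: 23 methyl angelate, methyl (2Z)-2-methylbut-2-enoate
Product: 24 (2Z)-2-methylbut-2-en-1-ol
Conditions: LiAlH4, Et2O, 0 °C
Reagents that add atoms: none
Why: Hydride reduction of an α,β-unsaturated ester to the allylic alcohol; the Z geometry is retained under these non-equilibrating conditions.

Step 17
Reactants: 24 (2Z)-2-methylbut-2-en-1-ol
Product: 25 [(2R,3S)-2,3-dimethyloxiran-2-yl]methanol
Conditions: Ti(OiPr)4 (10 mol %), D-(−)-diisopropyl tartrate (13 mol %), tBuOOH, 4 Å MS, CH2Cl2, −20 °C
Reagents that add atoms: tert-butyl hydroperoxide, CC(C)(C)OO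
Why: Sharpless asymmetric epoxidation; the D-(−)-tartrate delivers oxygen to the face of the Z trisubstituted allylic alcohol that gives the (2R,3S)-epoxy alcohol, and the cis relationship of CH2OH and the C3 methyl follows from the Z alkene.

Step 18
Reactants: 25 [(2R,3S)-2,3-dimethyloxiran-2-yl]methanol
Product: 26 (2S,3S)-2,3-dimethyloxirane-2-carboxylic acid (epoxyangelic acid)
Conditions: RuCl3·xH2O (2 mol %), NaIO4 (4 equiv), MeCN/EtOAc/H2O, rt
Reagents that add atoms: water, O (second carboxyl oxygen, through the aldehyde hydrate; NaIO4 is the terminal oxidant)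
Why: Catalytic RuO4 oxidation converts primary 2,3-epoxy alcohols into glycidic acids without opening the epoxide; the C2 descriptor changes from R to S only because the priorities change.

Step 19
Reactants: 22 (3aS,4R,5R,6Z,10E,11aS)-5-hydroxy-6,10-dimethyl-4-(triethylsilyloxy)-3a,4,5,8,9,11a-hexahydrocyclodeca[b]furan-2(3H)-one; 26 (2S,3S)-2,3-dimethyloxirane-2-carboxylic acid
Product: 28 (3aS,4R,5R,6Z,10E,11aS)-6,10-dimethyl-2-oxo-4-(triethylsilyloxy)-2,3,3a,4,5,8,9,11a-octahydrocyclodeca[b]furan-5-yl (2S,3S)-2,3-dimethyloxirane-2-carboxylate, via mixed anhydride 27 (not isolated)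
Conditions: 26, 2,4,6-Cl3C6H2COCl, Et3N, THF, rt; then 22, DMAP, PhMe, rt
Reagents that add atoms: none
Why: Yamaguchi esterification; the ortho chlorines shield the aroyl carbonyl of 27, so DMAP takes up the epoxy-acyl group and transfers it to the hindered allylic C9 hydroxyl; O8 is silylated, so only O9 can react, and the acid has no α-hydrogen and cannot epimerise.

Step 20
Reactants: 28 (3aS,4R,5R,6Z,10E,11aS)-6,10-dimethyl-2-oxo-4-(triethylsilyloxy)-2,3,3a,4,5,8,9,11a-octahydrocyclodeca[b]furan-5-yl (2S,3S)-2,3-dimethyloxirane-2-carboxylate
Product: 32 (3aS,4R,5R,6Z,10E,11aS)-6,10-dimethyl-3-methylidene-2-oxo-4-(triethylsilyloxy)-2,3,3a,4,5,8,9,11a-octahydrocyclodeca[b]furan-5-yl (2S,3S)-2,3-dimethyloxirane-2-carboxylate, via lithium enolate 29 (not isolated), via Mannich base 30 (not isolated), via methiodide 31 (not isolated)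
Conditions: LiN(iPr)2 (1.2 equiv), THF, −78 °C; CH2=NMe2+ I−, −78 → 0 °C; then MeI, CH2Cl2/MeOH, rt; then aq. NaHCO3, rt
Reagents that add atoms: Eschenmoser's salt (N,N-dimethylmethyleneiminium iodide), C=[N+](C)C.[I-]
Why: α-Methylenation of a lactone through its enolate; C11 is the only acidic position (the C9 ester has no α-hydrogen), aminomethylation of 29 gives 30, and exhaustive methylation to 31 followed by Hofmann-type elimination with bicarbonate unveils C11=C13; the short enolate lifetime at −78 °C limits acyl transfer to the C9 ester.

Step 21
Reactants: 32 (3aS,4R,5R,6Z,10E,11aS)-6,10-dimethyl-3-methylidene-2-oxo-4-(triethylsilyloxy)-2,3,3a,4,5,8,9,11a-octahydrocyclodeca[b]furan-5-yl (2S,3S)-2,3-dimethyloxirane-2-carboxylate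
Product: 33 (3aR,4R,5R,6Z,10E,11aS)-4-hydroxy-6,10-dimethyl-3-methylidene-2-oxo-2,3,3a,4,5,8,9,11a-octahydrocyclodeca[b]furan-5-yl (2S,3S)-2,3-dimethyloxirane-2-carboxylate (CNP0213766.2)
Conditions: HF·pyridine, pyridine, THF, 0 °C
Reagents that add atoms: none
Why: Fluoride-mediated cleavage of the triethylsilyl ether under buffered, non-basic conditions, chosen to avoid O9-to-O8 acyl migration and conjugate addition to the methylene lactone; epoxide and alkenes are inert at 0 °C.

## Compound list

1 | geranyl acetate, (2E)-3,7-dimethylocta-2,6-dien-1-yl acetate | CC(C)=CCC/C(C)=C/COC(C)=O | starting material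
2 | (2E)-5-(3,3-dimethyloxiran-2-yl)-3-methylpent-2-en-1-yl acetate (racemic) | CC1(C)OC1CC/C(C)=C/COC(C)=O | intermediate
3 | (2E)-6,7-dihydroxy-3,7-dimethyloct-2-en-1-yl acetate (racemic diol) | CC(C)(O)C(O)CC/C(C)=C/COC(C)=O | intermediate
4 | (2E)-3-methyl-6-oxohex-2-en-1-yl acetate | O=CCC/C(C)=C/COC(C)=O | intermediate
5 | ethyl 2-[bis(2,2,2-trifluoroethoxy)phosphoryl]propanoate | CCOC(=O)C(C)P(=O)(OCC(F)(F)F)OCC(F)(F)F | starting material
6 | ethyl (2Z,6E)-8-acetoxy-2,6-dimethylocta-2,6-dienoate | CCOC(=O)/C(C)=C\CC/C(C)=C/COC(C)=O | intermediate
7 | (2Z,6E)-8-hydroxy-N-methoxy-N,2,6-trimethylocta-2,6-dienamide | CON(C)C(=O)/C(C)=C\CC/C(C)=C/CO | intermediate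
8 | (2Z,6E)-N-methoxy-N,2,6-trimethyl-8-oxoocta-2,6-dienamide | CON(C)C(=O)/C(C)=C\CC/C(C)=C/C=O | intermediate
9 | vinylmagnesium bromide | C=C[Mg]Br | starting material
10 | divinylzinc | C=C[Zn]C=C | intermediate
11 | (2Z,6E,8R)-8-hydroxy-N-methoxy-N,2,6-trimethyldeca-2,6,9-trienamide | CON(C)C(=O)/C(C)=C\CC/C(C)=C/[C@H](O)C=C | intermediate
12 | ethyl vinyl ether | C=COCC | starting material
13 | (2Z,6E,8R)-8-(2-bromo-1-ethoxyethoxy)-N-methoxy-N,2,6-trimethyldeca-2,6,9-trienamide (acetal epimers, one shown) | CON(C)C(=O)/C(C)=C\CC/C(C)=C/[C@H](O[C@@H](CBr)OCC)C=C | intermediate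
14 | (4Z,8E,10R)-10-(2-bromo-1-ethoxyethoxy)-4,8-dimethyldodeca-1,4,8,11-tetraen-3-one (acetal epimers, one shown) | C=CC(=O)/C(C)=C\CC/C(C)=C/[C@H](O[C@@H](CBr)OCC)C=C | intermediate
15 | (2Z,4R,5E,9Z)-4-(2-bromo-1-ethoxyethoxy)-6,10-dimethylcyclodeca-2,5,9-trien-1-one (acetal epimers, one shown) | C1C/C=C(/C)C(=O)/C=C\[C@@H](O[C@@H](CBr)OCC)/C=C1\C | intermediate
16 | (3aR,6Z,10E,11aR)-2-ethoxy-6,10-dimethyl-3,3a,4,8,9,11a-hexahydrocyclodeca[b]furan-5(2H)-one (cis-fused; acetal epimers, one shown) | C1[C@@H](OCC)O[C@H]2/C=C(\C)CC/C=C(/C)C(=O)C[C@@H]12 | intermediate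
17 | (3aR,6Z,10E,11aR)-2-hydroxy-6,10-dimethyl-3,3a,4,8,9,11a-hexahydrocyclodeca[b]furan-5(2H)-one (lactol, both anomers) | C1C(O)O[C@H]2/C=C(\C)CC/C=C(/C)C(=O)C[C@@H]12 | intermediate
18 | (3aS,6Z,10E,11aR)-6,10-dimethyl-3a,4,8,9-tetrahydrocyclodeca[b]furan-2,5(3H,11aH)-dione | C1C(=O)O[C@H]2/C=C(\C)CC/C=C(/C)C(=O)C[C@@H]12 | intermediate
19 | sodium C8=C9 enolate of 18 | C1C(=O)O[C@H]2/C=C(\C)CC/C=C(/C)C([O-])=C[C@@H]12.[Na+] | intermediate
20 | (3aR,4R,6Z,10E,11aS)-4-hydroxy-6,10-dimethyl-3a,4,8,9-tetrahydrocyclodeca[b]furan-2,5(3H,11aH)-dione | C1C(=O)O[C@H]2/C=C(\C)CC/C=C(/C)C(=O)[C@H](O)[C@@H]12 | intermediate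
21 | (3aS,4R,6Z,10E,11aS)-6,10-dimethyl-4-(triethylsilyloxy)-3a,4,8,9-tetrahydrocyclodeca[b]furan-2,5(3H,11aH)-dione | C1C(=O)O[C@H]2/C=C(\C)CC/C=C(/C)C(=O)[C@H](O[Si](CC)(CC)CC)[C@@H]12 | intermediate
22 | (3aS,4R,5R,6Z,10E,11aS)-5-hydroxy-6,10-dimethyl-4-(triethylsilyloxy)-3a,4,5,8,9,11a-hexahydrocyclodeca[b]furan-2(3H)-one | C1C(=O)O[C@H]2/C=C(\C)CC/C=C(/C)[C@@H](O)[C@H](O[Si](CC)(CC)CC)[C@@H]12 | intermediate
23 | methyl angelate, methyl (2Z)-2-methylbut-2-enoate | C/C=C(/C)C(=O)OC | starting material
24 | (2Z)-2-methylbut-2-en-1-ol | C/C=C(/C)CO | intermediate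
25 | [(2R,3S)-2,3-dimethyloxiran-2-yl]methanol | OC[C@@]1(C)O[C@H]1C | intermediate
26 | (2S,3S)-2,3-dimethyloxirane-2-carboxylic acid | OC(=O)[C@@]1(C)O[C@H]1C | intermediate
27 | (2S,3S)-2,3-dimethyloxirane-2-carboxylic 2,4,6-trichlorobenzoic anhydride | O=C(OC(=O)[C@@]1(C)O[C@H]1C)c1c(Cl)cc(Cl)cc1Cl | intermediate
28 | (3aS,4R,5R,6Z,10E,11aS)-6,10-dimethyl-2-oxo-4-(triethylsilyloxy)-2,3,3a,4,5,8,9,11a-octahydrocyclodeca[b]furan-5-yl (2S,3S)-2,3-dimethyloxirane-2-carboxylate | C1C(=O)O[C@H]2/C=C(\C)CC/C=C(/C)[C@@H](OC(=O)[C@@]3(C)O[C@H]3C)[C@H](O[Si](CC)(CC)CC)[C@@H]12 | intermediate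
29 | lithium C11=C12 enolate of 28 | C1=C([O-])O[C@H]2/C=C(\C)CC/C=C(/C)[C@@H](OC(=O)[C@@]3(C)O[C@H]3C)[C@H](O[Si](CC)(CC)CC)[C@@H]12.[Li+] | intermediate
30 | 11-(dimethylaminomethyl) derivative of 28 (C11 epimers) | CN(C)CC1C(=O)O[C@H]2/C=C(\C)CC/C=C(/C)[C@@H](OC(=O)[C@@]3(C)O[C@H]3C)[C@H](O[Si](CC)(CC)CC)[C@@H]12 | intermediate
31 | trimethylammonium iodide derived from 30 | C[N+](C)(C)CC1C(=O)O[C@H]2/C=C(\C)CC/C=C(/C)[C@@H](OC(=O)[C@@]3(C)O[C@H]3C)[C@H](O[Si](CC)(CC)CC)[C@@H]12.[I-] | intermediate
32 | (3aS,4R,5R,6Z,10E,11aS)-6,10-dimethyl-3-methylidene-2-oxo-4-(triethylsilyloxy)-2,3,3a,4,5,8,9,11a-octahydrocyclodeca[b]furan-5-yl (2S,3S)-2,3-dimethyloxirane-2-carboxylate | C=C1C(=O)O[C@H]2/C=C(\C)CC/C=C(/C)[C@@H](OC(=O)[C@@]3(C)O[C@H]3C)[C@H](O[Si](CC)(CC)CC)[C@@H]12 | intermediate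
33 | (3aR,4R,5R,6Z,10E,11aS)-4-hydroxy-6,10-dimethyl-3-methylidene-2-oxo-2,3,3a,4,5,8,9,11a-octahydrocyclodeca[b]furan-5-yl (2S,3S)-2,3-dimethyloxirane-2-carboxylate | C=C1C(=O)O[C@H]2/C=C(\C)CC/C=C(/C)[C@@H](OC(=O)[C@@]3(C)O[C@H]3C)[C@H](O)[C@@H]12 | target

## Step count and least certain steps

Total: 21 steps. Longest linear sequence: 18 steps (steps 1–15 and 19–21 from 1); the acid branch (steps 16–18) has 3 steps.

Step 10 (key step). What is most likely to go wrong is the partition of the cyclising radical between the two rotamers about C6–C7, i.e. poor facial selectivity leading to the trans-fused ring, because the open-chain preference of Z-allylic haloacetals (H6 eclipsing the alkene) points that way and only the ring constraint opposes it. Secondary risks are competing 5-exo closure onto C5 and transannular addition of the C8 radical to C4=C5. The fallback uses the trans preference instead of fighting it. It sets out from 8: step 6 is run with the (1S,2R)-ligand to give the (S)-carbinol F1, which is taken through steps 7–9 to the bromoacetal F2, the vinyl ketone F3 and the C6-epimeric ring trienone F4. Radical cyclisation under the conditions of step 10 then sets C7 correctly relative to the wrong C6 and gives the trans-fused acetal F5. Steps 11 and 12 convert F5 via the lactol F6 into the trans-fused keto lactone F7. Saponification (LiOH, THF/H2O) gives the hydroxy acid F8, and Mitsunobu lactonisation (PPh3, diisopropyl azodicarboxylate) closes the ring with inversion at the allylic C6 and comes back to the route at 18.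

Step 9. What is most likely to go wrong is oligomerisation by cross-metathesis because closure of the strained, electron-poor dienone ring is slow, or ring-contracting metathesis onto C4=C5 from the ketone-side carbene. The fallback closes the ring at the alcohol oxidation level. It sets out from 13: iBu2AlH (THF, −78 °C) reduces the Weinreb amide to the Z enal F9, CH2=CHMgBr gives the bis-allylic carbinol F10 (both C9 epimers), ring-closing metathesis of this more flexible, electron-richer diene gives the cyclic dienol F11, and MnO2 oxidation comes back to the route at 15.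

Step 13. What is most likely to go wrong is poor facial selectivity of oxygen transfer to the enolate, because the argument rests on a model of a mobile ring; partial enolisation toward the lactone is a lesser risk. The fallback inverts instead of re-optimising and sets out from 18. If oxidation gives mainly the C8 epimer F12, Mitsunobu reaction with chloroacetic acid (PPh3, diisopropyl azodicarboxylate; SN2 at a carbon α to a ketone is fast) gives the inverted chloroacetate F13, and thiourea/NaHCO3 in ethanol removes the chloroacetyl group under nearly neutral conditions to come back to the route at 20.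

Step 15. What is most likely to go wrong is hydride delivery to the wrong face of C9 because the ring conformation overrides the Felkin–Anh preference; silyl migration from O8 to O9 at the alkoxide stage is a lesser risk. The fallback sets out from 21. If the C9 epimer F14 predominates, it is esterified directly with 26 under Mitsunobu conditions (PPh3, diisopropyl azodicarboxylate), which forms the C9–O bond with inversion and comes back to the route at 28, replacing step 19.

Step 6. What is most likely to go wrong is erosion of enantioselectivity through uncatalysed background addition or through binding of zinc to the amide. The fallback is a resolution and sets out from 8. CH2=CHMgBr at −78 °C gives the racemic carbinol F15. Sharpless kinetic resolution (Ti(OiPr)4, L-(+)-diisopropyl tartrate, tBuOOH about 0.6 equiv, −20 °C) epoxidises the fast-reacting (S)-enantiomer at the trisubstituted alkene to the epoxy alcohol F16 and leaves the (R)-enantiomer, which is 11.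

## Further compounds

F1 | step 10 | (2Z,6E,8S)-8-hydroxy-N-methoxy-N,2,6-trimethyldeca-2,6,9-trienamide (enantiomer of 11) | CON(C)C(=O)/C(C)=C\CC/C(C)=C/[C@@H](O)C=C
F2 | step 10 | (8S)-bromoacetal, C8 epimer series of 13 (both acetal epimers) | CON(C)C(=O)/C(C)=C\CC/C(C)=C/[C@@H](OC(CBr)OCC)C=C
F3 | step 10 | (10S)-vinyl ketone, C10 epimer series of 14 (both acetal epimers) | C=CC(=O)/C(C)=C\CC/C(C)=C/[C@@H](OC(CBr)OCC)C=C
F4 | step 10 | C6-epimeric ring trienone bromoacetal (4S analogue of 15, both acetal epimers) | C1C/C=C(/C)C(=O)/C=C\[C@H](OC(CBr)OCC)/C=C1\C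
F5 | step 10 | trans-fused bicyclic acetal ketone (C6 epimer of 16, both acetal epimers) | C1C(OCC)O[C@@H]2/C=C(\C)CC/C=C(/C)C(=O)C[C@@H]12
F6 | step 10 | trans-fused lactol (C6 epimer of 17) | C1C(O)O[C@@H]2/C=C(\C)CC/C=C(/C)C(=O)C[C@@H]12
F7 | step 10 | trans-fused keto lactone (C6 epimer of 18) | C1C(=O)O[C@@H]2/C=C(\C)CC/C=C(/C)C(=O)C[C@@H]12
F8 | step 10 | hydroxy acid from F7 (C6 hydroxyl, C7 CH2CO2H, C9 ketone) | OC(=O)C[C@@H]1CC(=O)/C(C)=C\CC/C(C)=C/[C@H]1O
F9 | step 9 | (2Z,6E,8R)-8-(2-bromo-1-ethoxyethoxy)-2,6-dimethyldeca-2,6,9-trienal | O=C/C(C)=C\CC/C(C)=C/[C@H](O[C@@H](CBr)OCC)C=C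
F10 | step 9 | (4Z,8E,10R)-10-(2-bromo-1-ethoxyethoxy)-4,8-dimethyldodeca-1,4,8,11-tetraen-3-ol (both C3 epimers) | C=CC(O)/C(C)=C\CC/C(C)=C/[C@H](O[C@@H](CBr)OCC)C=C
F11 | step 9 | (2Z,4R,5E,9Z)-4-(2-bromo-1-ethoxyethoxy)-6,10-dimethylcyclodeca-2,5,9-trien-1-ol (both C1 epimers) | C1C/C=C(/C)C(O)/C=C\[C@@H](O[C@@H](CBr)OCC)/C=C1\C
F12 | step 13 | C8 epimer of 20 | C1C(=O)O[C@H]2/C=C(\C)CC/C=C(/C)C(=O)[C@@H](O)[C@@H]12
F13 | step 13 | chloroacetate of 20 (C8 configured as in 20) | C1C(=O)O[C@H]2/C=C(\C)CC/C=C(/C)C(=O)[C@H](OC(=O)CCl)[C@@H]12
F14 | step 15 | C9 epimer of 22 | C1C(=O)O[C@H]2/C=C(\C)CC/C=C(/C)[C@H](O)[C@H](O[Si](CC)(CC)CC)[C@@H]12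
F15 | step 6 | racemic 8-hydroxy-N-methoxy-N,2,6-trimethyldeca-2,6,9-trienamide (2Z,6E) | CON(C)C(=O)/C(C)=C\CC/C(C)=C/C(O)C=C
F16 | step 6 | epoxy alcohol formed from the (S)-enantiomer of F15 (oxirane at the former trisubstituted alkene next to the carbinol) | CON(C)C(=O)/C(C)=C\CC[C@]1(C)O[C@H]1[C@@H](O)C=C
A1 | alternative 1 | open-chain E-alkenyl iodide aldehyde (C7 CH2CO2Me, O8 p-methoxybenzyl, O9 tert-butyldimethylsilyl) | I/C=C(\C)CC/C=C(/C)[C@@H](O[Si](C)(C)C(C)(C)C)[C@H](OCc1ccc(OC)cc1)[C@@H](CC(=O)OC)C=O
A2 | alternative 1 | ten-membered cis-lactone with O8 p-methoxybenzyl ether and O9 tert-butyldimethylsilyl ether | C1C(=O)O[C@H]2/C=C(\C)CC/C=C(/C)[C@@H](O[Si](C)(C)C(C)(C)C)[C@H](OCc3ccc(OC)cc3)[C@@H]12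
A3 | alternative 2 | trans-decalin lactone: angular C9 hydroxyl, angular C4 methyl, equatorial C5 mesylate, C1=C10 alkene, O8 triethylsilyl ether | C1C(=O)O[C@H]2[C@@H](OS(C)(=O)=O)[C@]3(C)CCC=C(C)[C@@]3(O)[C@H](O[Si](CC)(CC)CC)[C@@H]12
A4 | alternative 2 | ten-membered C9 ketone with cis-lactone and O8 triethylsilyl ether (identical with 21) | C1C(=O)O[C@H]2/C=C(\C)CC/C=C(/C)C(=O)[C@H](O[Si](CC)(CC)CC)[C@@H]12
A5 | alternative 3 | ten-membered ring with free C6 hydroxyl, C7 ethynyl, O8 triethylsilyl ether and O9 epoxyangelate | O[C@H]1/C=C(\C)CC/C=C(/C)[C@@H](OC(=O)[C@@]2(C)O[C@H]2C)[C@H](O[Si](CC)(CC)CC)[C@H]1C#C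
A6 | alternative 3 | O8 triethylsilyl ether of the target (identical with 32) | C=C1C(=O)O[C@H]2/C=C(\C)CC/C=C(/C)[C@@H](OC(=O)[C@@]3(C)O[C@H]3C)[C@H](O[Si](CC)(CC)CC)[C@@H]12
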